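**Retrosynthetic overview**
Chroman numbering is used: ring A is the benzo ring (C4a–C8a), ring B is the aryl group on C2, and ring C is the dihydropyran O1–C2–C3–C4–C4a–C8a.
Enabling feature: O1–C8a=C4a–C4 is a phenol oxygen ortho to a benzylic CH, so ring A is a latent o-quinone methide (C4 plus isobutyl is 3-methylbutanal). C2–C3 is the former double bond of an (E)-isopentenyl-phloroglucinol, and ring B stabilises charge at C2.
Key disconnection: ring C is cut at C4–C4a, C3–C4 and O1–C2 into a ring-A phenol, 3-methylbutanal and a ring-B styrene. These are joined in one flask by boron-templated ortho-hydroxyalkylation and a chiral phosphoric acid catalysed oxa-[4+2] that sets C2, C3 and C4.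
Ring A brings its 6-formyl group and two methyl ethers, so it has one free OH and gives one o-quinone methide. Ring B arrives as its tri-O-allyl ether, is freed and formylated twice, and ring A is demethylated last.
Ring order: rings A and B are bought as benzene rings, and ring C is the only skeleton ring made and is closed last. A temporary dioxaborinine ring is formed and removed in the same flask.

Key step: step 4

Assumption (remark on the chemistry): the sense of induction of the acid in step 4 cannot be taken from a close analogue. (R)-TRIP is written; the equally available (S)-acid is to be used if a test run shows the opposite sense.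

**Step 1**
Reactants: 1 2,4,6-trihydroxybenzaldehyde
Product: 2 2,4,6-tris(allyloxy)benzaldehyde
Conditions: allyl bromide (3.6 equiv), K2CO3, DMF, 50 °C
Reagents that add atoms: allyl bromide, C=CCBr
Why: Williamson ether synthesis in which the three phenoxides are O-allylated, C-allylation being held back by the electron-withdrawing formyl group; no stereocentre is formed.

**Step 2**
Reactants: 2 2,4,6-tris(allyloxy)benzaldehyde
Product: 3 (±)-3-methyl-1-[2,4,6-tris(allyloxy)phenyl]butan-1-ol
Conditions: i-BuMgBr, THF, 0 °C; sat. aq. NH4Cl
Reagents that add atoms: isobutylmagnesium bromide, CC(C)C[Mg]Br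
Why: Grignard 1,2-addition to an aryl aldehyde that has no acidic or competing electrophilic group; the carbinol centre is racemic and is erased in step 3.

**Step 3**
Reactants: 3 (±)-3-methyl-1-[2,4,6-tris(allyloxy)phenyl]butan-1-ol
Product: 4 (E)-1,3,5-tris(allyloxy)-2-(3-methylbut-1-en-1-yl)benzene
Conditions: PPTS (5 mol%), 4 Å MS, PhMe, 60 °C
Reagents that add atoms: none
Why: acid-catalysed E1 dehydration through the 2,4,6-trialkoxybenzyl cation, in which only the CH2 group can lose a proton and the E-alkene should form because the Z-isomer would press the isopropyl group against an ortho allyloxy group.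

**Step 4**
Reactants: 5 4-hydroxy-2,6-dimethoxybenzaldehyde; 6 3-methylbutanal (isovaleraldehyde); 4 (E)-1,3,5-tris(allyloxy)-2-(3-methylbut-1-en-1-yl)benzene
Product: 10 (2R,3R,4S)-4-isobutyl-3-isopropyl-5,7-dimethoxy-2-[2,4,6-tris(allyloxy)phenyl]chromane-6-carbaldehyde, via dioxaborinine 7 (not isolated), via benzylic alcohol 8 (not isolated), via o-quinone methide 9 (not isolated)
Conditions: 5, 6 (1.2 equiv), PhB(OH)2 (1.1 equiv), EtCO2H (10 mol%), PhMe, 90 °C, 4 Å MS; pinacol (1.1 equiv), rt; then 4 (1.5 equiv), (R)-TRIP (10 mol%), 5 Å MS, 0 °C
Reagents that add atoms: none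
Why: Proposed new method: phenylboronic acid ties phenol 5 and aldehyde 6 together and delivers the aldehyde carbon to the ortho carbon (boronic acid templated ortho-hydroxyalkylation of phenols) to give 7, pinacol sets 8 free, and the chiral phosphoric acid dehydrates 8 to the hydrogen-bonded o-quinone methide 9, which adds styrene 4 in an inverse-electron-demand oxa-[4+2] cycloaddition. The closest known reaction types are the racemic, thermal three-component domino Knoevenagel/hetero-Diels–Alder reaction of formylated phloroglucinols with 3-methylbutanal and alkenes and the chiral Brønsted acid catalysed cycloaddition of preformed, aryl-substituted o-quinone methides with styrenes; new are the alkyl-substituted o-quinone methide, the β-branched styrene and the one-flask assembly. Ring C is closed by an asynchronous, suprafacial [4+2] addition across O1=C8a–C4a=C4, with C3–C4 formed ahead of O1–C2 because ring B stabilises charge at C2, which also fixes the orientation (aryl on C2, isopropyl on C3). The trans relation of C2 and C3 is copied from the E double bond of 4, and C4 is controlled by the 5-methoxy group, which, buttressed by the 6-formyl group, pushes the isobutyl group of 9 to the side of the carbonyl oxygen (Z) and later into the pseudoaxial position, so that the aryl-endo/isopropyl-exo approach should give the 3,4-cis, 2,4-trans array. The absolute configuration is set by the phosphate, which is bound to O1 of 9 and leaves one face of C4 open. The step needs a single o-quinone methide and cross- over self-reaction: 5 has only one free OH with two equivalent ortho carbons (hence 6-CHO and 8-H), and the formyl group makes 9 electron-poor and its own styrene tautomer a poor partner, while 4 is the most electron-rich π bond in the flask.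

**Step 5**
Reactants: 10 (2R,3R,4S)-4-isobutyl-3-isopropyl-5,7-dimethoxy-2-[2,4,6-tris(allyloxy)phenyl]chromane-6-carbaldehyde
Product: 11 (2R,3R,4S)-4-isobutyl-3-isopropyl-5,7-dimethoxy-2-(2,4,6-trihydroxyphenyl)chromane-6-carbaldehyde
Conditions: Pd(PPh3)4 (5 mol%), N-methylaniline (6 equiv), THF, rt
Reagents that add atoms: none
Why: Tsuji–Trost-type Pd(0) deallylation in which the aryl allyl ethers ionise to π-allylpalladium and phenoxide and the weakly basic amine takes up the allyl groups, so that the methyl ethers, the aldehyde, the O1–C2 bond and the three stereocentres are left alone.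

**Step 6**
Reactants: 11 (2R,3R,4S)-4-isobutyl-3-isopropyl-5,7-dimethoxy-2-(2,4,6-trihydroxyphenyl)chromane-6-carbaldehyde
Product: 12 5-[(2R,3R,4S)-6-formyl-4-isobutyl-3-isopropyl-5,7-dimethoxychroman-2-yl]-2,4,6-trihydroxyisophthalaldehyde
Conditions: POCl3 (3 equiv), DMF (3 equiv), EtOAc, 0 °C → rt; then H2O, 40 °C
Reagents that add atoms: N,N-dimethylformamide, CN(C)C=O; water, O
Why: twofold Vilsmeier–Haack formylation in which the weak chloroiminium electrophile attacks the two free CH positions of the free phloroglucinol ring B, whereas C8–H belongs to an etherified, formyl-deactivated ring of the kind at which this reagent stops, and an O1–C2 bond opened by HCl should reclose to the more stable 2,3-trans isomer.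

**Step 7**
Reactants: 12 5-[(2R,3R,4S)-6-formyl-4-isobutyl-3-isopropyl-5,7-dimethoxychroman-2-yl]-2,4,6-trihydroxyisophthalaldehyde
Product: 13 5-[(2R,3R,4S)-6-formyl-5,7-dihydroxy-4-isobutyl-3-isopropylchroman-2-yl]-2,4,6-trihydroxyisophthalaldehyde (target)
Conditions: BBr3 (10 equiv), CH2Cl2, −78 °C → rt; then ice/H2O
Reagents that add atoms: none
Why: Lewis acid cleavage of aryl methyl ethers with BBr3, helped by chelation of boron between the 6-formyl oxygen and the flanking methoxy oxygens, while the doubly formylated ring B no longer supports ionisation at C2, so the stereocentres are kept.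

**Compound list**
1 | 2,4,6-trihydroxybenzaldehyde | O=Cc1c(O)cc(O)cc1O | starting material
2 | 2,4,6-tris(allyloxy)benzaldehyde | O=Cc1c(OCC=C)cc(OCC=C)cc1OCC=C | intermediate
3 | (±)-3-methyl-1-[2,4,6-tris(allyloxy)phenyl]butan-1-ol | CC(C)CC(O)c1c(OCC=C)cc(OCC=C)cc1OCC=C | intermediate
4 | (E)-1,3,5-tris(allyloxy)-2-(3-methylbut-1-en-1-yl)benzene | CC(C)/C=C/c1c(OCC=C)cc(OCC=C)cc1OCC=C | intermediate
5 | 4-hydroxy-2,6-dimethoxybenzaldehyde | COc1cc(O)cc(OC)c1C=O | starting material
6 | 3-methylbutanal | CC(C)CC=O | starting material
7 | (±)-4-isobutyl-5,7-dimethoxy-2-phenyl-4H-1,3,2-benzodioxaborinine-6-carbaldehyde | COc1cc2OB(c3ccccc3)OC(CC(C)C)c2c(OC)c1C=O | intermediate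
8 | (±)-4-hydroxy-3-(1-hydroxy-3-methylbutyl)-2,6-dimethoxybenzaldehyde | COc1cc(O)c(C(O)CC(C)C)c(OC)c1C=O | intermediate
9 | (3Z)-2,6-dimethoxy-3-(3-methylbutylidene)-4-oxocyclohexa-1,5-diene-1-carbaldehyde | CC(C)C/C=C1\C(=O)C=C(OC)C(C=O)=C1OC | intermediate
10 | (2R,3R,4S)-4-isobutyl-3-isopropyl-5,7-dimethoxy-2-[2,4,6-tris(allyloxy)phenyl]chromane-6-carbaldehyde | CC(C)C[C@@H]1c2c(cc(OC)c(C=O)c2OC)O[C@@H](c2c(OCC=C)cc(OCC=C)cc2OCC=C)[C@@H]1C(C)C | intermediate
11 | (2R,3R,4S)-4-isobutyl-3-isopropyl-5,7-dimethoxy-2-(2,4,6-trihydroxyphenyl)chromane-6-carbaldehyde | CC(C)C[C@@H]1c2c(cc(OC)c(C=O)c2OC)O[C@@H](c2c(O)cc(O)cc2O)[C@@H]1C(C)C | intermediate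
12 | 5-[(2R,3R,4S)-6-formyl-4-isobutyl-3-isopropyl-5,7-dimethoxychroman-2-yl]-2,4,6-trihydroxyisophthalaldehyde | CC(C)C[C@@H]1c2c(cc(OC)c(C=O)c2OC)O[C@@H](c2c(O)c(C=O)c(O)c(C=O)c2O)[C@@H]1C(C)C | intermediate
13 | 5-[(2R,3R,4S)-6-formyl-5,7-dihydroxy-4-isobutyl-3-isopropylchroman-2-yl]-2,4,6-trihydroxyisophthalaldehyde | CC(C)C[C@@H]1c2c(cc(O)c(C=O)c2O)O[C@@H](c2c(O)c(C=O)c(O)c(C=O)c2O)[C@@H]1C(C)C | target

**Total step count:** 7. **Longest linear sequence:** 7 (steps 1–7 from 1; compounds 5 and 6 enter at step 4 without prior steps).

**Steps most likely to fail**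

Step 4 (Proposed new method).
- What may go wrong: 9 may tautomerise to its o-hydroxystyrene, which then cycloadds to further 9. The free CH positions of ring B in 4 may attack by a Friedel–Crafts path instead of the double bond. Facial selectivity under the chiral acid may be poor, and part of the material may leak through the E-o-quinone methide to the all-trans diastereomer.
- Fallback, known chemistry, from 4, 5 and 6 back to 10: 5, 6 and phenylboronic acid are condensed as before, 7 is cleaved with pinacol, and benzylic alcohol 8 is isolated. Alcohol 8 and styrene 4 are then heated in toluene at about 110 °C without any chiral additive. This is thermal dehydration of an o-hydroxybenzyl alcohol with hetero-Diels–Alder trapping of the o-quinone methide by a styrene.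
- This should give the racemate, that is 10 together with its enantiomer (2S,3S,4R)-4-isobutyl-3-isopropyl-5,7-dimethoxy-2-[2,4,6-tris(allyloxy)phenyl]chromane-6-carbaldehyde F1. The enantiomers are separated by preparative HPLC or SFC on a polysaccharide chiral phase, the configuration is assigned by ECD, and 10 goes on to step 5.

Step 6.
- What may go wrong: acid may open O1–C2 in the very electron-rich 11 with loss of the C3 proton, which scrambles C3. The reaction may stop after the first formylation, or the phenols may be O-formylated or phosphorylated in a way that does not hydrolyse cleanly.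
- Fallback, from 11 back to 12: magnesium phenolate directed ortho-formylation (Casnati–Skattebøl formylation; MgCl2, Et3N, paraformaldehyde, MeCN, reflux). It runs in a basic medium and can only formylate carbons ortho to a free phenol. Ring A has no free phenol, so C8 is excluded by the mechanism. New compounds: none F0.

Step 7.
- What may go wrong: only the first of the two methoxy groups that flank the same formyl group may be cleaved. Formyl groups may be attacked by bromide, or the benzylic O1–C2 ether may be cleaved by the Lewis acid.
- Fallback, from 12 back to 13: nucleophilic SN2 demethylation with a soft thiolate under basic conditions (lithium 4-methylbenzenethiolate, DMPU/toluene, about 110 °C, then acidic work-up). This type of cleavage is used for methyl ethers ortho to formyl groups in phloroglucinols and avoids any Lewis acid. New compounds: none F0.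

**Further compounds**
F1 | step 4 | (2S,3S,4R)-4-isobutyl-3-isopropyl-5,7-dimethoxy-2-[2,4,6-tris(allyloxy)phenyl]chromane-6-carbaldehyde (enantiomer of 10) | CC(C)C[C@H]1c2c(cc(OC)c(C=O)c2OC)O[C@H](c2c(OCC=C)cc(OCC=C)cc2OCC=C)[C@H]1C(C)C
F0 | step 6 | none | none
F0 | step 7 | none | none
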